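**Plan**
Retrosynthetic cuts, in order: the O5–CH3 and O6–CH3 ethers. Aromatic ring A is then read as the tautomer of its 7,8-dihydro-5,6-dione and the C6–O bond is removed. Ring C is cut at C4a–C4 and O1–C2, and last the alkyne–CO2H carbon–carbon bond is cut.
Enabling feature: in ring A the atoms C8a (bearing O1), C4a (bearing the C4 acyl carbon) and C5 (bearing oxygen) form an O–C–C–C–O unit. This is the enol form of a 2-acylcyclohexane-1,3-dione. The parent dione is symmetrical, so its two oxygens are equivalent, and C6 is simply the α-carbon of the C5 ketone.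
Forward order: ring B is bought with the alkyne and ring A is bought as the saturated dione. Ring C (the 4-pyranone) closes in the key step, and ring A is aromatised last by proton shifts and then methylated.
C8–H of the bicyclic dione is a vinylogous 1,3-dicarbonyl proton and more acidic than C6–H. The C6 oxygen is therefore introduced through the 4,5-bis-enolate and not through a mono-enolate.
Stereochemistry: the target has none. The only stereocentre of the route (C6 of the acyloin) is made racemic and erased one step later.

Key step: step 3

Remark: cerosilin B has no stereocentre, axis or plane of chirality, so the achiral compound itself is the "single enantiomer" and no stereocontrol is planned.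

**Step 1**
Reactants: 1 5-ethynyl-1,2,3-trimethoxybenzene
Product: 4 3-(3,4,5-trimethoxyphenyl)propiolic acid, via lithium acetylide 2 (not isolated), via lithium propiolate 3 (not isolated)
Conditions: n-BuLi (1.05 equiv), THF, −78 °C; dry CO2, −78 °C → rt; 1 M HCl
Reagents that add atoms: carbon dioxide, O=C=O
Why: Carboxylation of a metal acetylide; the terminal alkyne proton is removed cleanly by one equivalent of n-BuLi at −78 °C, where ring lithiation next to methoxy does not compete, and the acetylide adds to CO2.

**Step 2**
Reactants: 4 3-(3,4,5-trimethoxyphenyl)propiolic acid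
Product: 5 3-(3,4,5-trimethoxyphenyl)propioloyl chloride
Conditions: (COCl)2 (1.2 equiv), DMF (cat.), CH2Cl2, 0 °C → rt, N2 sweep; evaporate, use crude
Reagents that add atoms: oxalyl chloride, O=C(Cl)C(=O)Cl
Why: Chloroiminium (Vilsmeier-type) catalysed acid chloride formation, standard for arylpropiolic acids; the low temperature and the escape of HCl as gas limit hydrochlorination of the triple bond, and going through the chloride avoids the symmetrical anhydride, which is prone to intramolecular dehydro-Diels–Alder reaction.

**Step 3**
Reactants: 5 3-(3,4,5-trimethoxyphenyl)propioloyl chloride; 6 cyclohexane-1,3-dione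
Product: 9 2-(3,4,5-trimethoxyphenyl)-7,8-dihydro-4H-chromene-4,5(6H)-dione, via enol ester 7 (not isolated), via 2-alkynoyl dione 8 (not isolated)
Conditions: 6, Et3N (1.05 equiv), MeCN, 0 °C, slow addition of 5; then Et3N (1.0 equiv), DMAP (0.25 equiv), rt; then 60 °C
Reagents that add atoms: none
Why: The triethylammonium enolate of 6 is acylated on oxygen to give 7, DMAP cleaves 7 to an N-acylpyridinium/dionate ion pair that recombines at the central carbon (C4a–C4), and the second equivalent of Et3N removes the acidic proton of 8 so that the shift does not reverse. On warming, a ring enolate oxygen of 8 adds to the aryl-bearing alkyne carbon (O1–C2) and the allenolate is protonated at C3 by Et3NH+. The closest known reactions are the nucleophile-catalysed rearrangement of enol esters of cyclic 1,3-diones to 2-acyl-1,3-diones and the amine- or DMAP-promoted cyclisation of o-alkynoylphenols to flavones. The one ring closed is the 4-pyranone, by 6-endo-dig oxa-Michael addition; the 5-exo-dig mode would put oxygen on the α-carbon against the polarisation of the ynone, and reversible addition of DMAP to the β-carbon steers the closure the same way. No stereocentre is formed. The step needs the 4-pyranone rather than the 2-pyranone (carbon conjugate addition, then lactonisation), which is secured because all of the dione is bound through its acyl bond at 0 °C to rt before heat is applied, while the choice between the two enol oxygens never arises because the symmetry of 6 makes them equivalent.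

**Step 4**
Reactants: 9 2-(3,4,5-trimethoxyphenyl)-7,8-dihydro-4H-chromene-4,5(6H)-dione
Product: 12 (±)-6-hydroxy-2-(3,4,5-trimethoxyphenyl)-7,8-dihydro-4H-chromene-4,5(6H)-dione, via dilithium bis-enolate 10 (not isolated), via dilithium acyloin salt 11 (not isolated)
Conditions: LDA (2.2 equiv, commercial solution), THF, −78 °C, 9 added to the base; 2-(phenylsulfonyl)-3-phenyloxaziridine (1.3 equiv), −78 °C; AcOH, −78 °C → rt
Reagents that add atoms: 2-(phenylsulfonyl)-3-phenyloxaziridine, O=S(=O)(N1OC1c1ccccc1)c1ccccc1
Why: Davis oxidation of a ketone enolate; two equivalents of LDA remove both C6–H and the more acidic vinylogous C8–H, so the same 4,5-bis-enolate results whichever proton leaves first, and, as with 1,3-dicarbonyl dianions, its less stabilised C5=C6 terminus should take the oxygen while the stabilised vinylogous diketonate remains and is reprotonated on the acid quench; the C6 stereocentre is formed as a racemate without control and disappears in step 5.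

**Step 5**
Reactants: 12 (±)-6-hydroxy-2-(3,4,5-trimethoxyphenyl)-7,8-dihydro-4H-chromene-4,5(6H)-dione
Product: 15 5,6-dihydroxy-2-(3,4,5-trimethoxyphenyl)-4H-chromen-4-one, via alkoxysulfonium chloride 13 (not isolated), via 7,8-dihydro-4,5,6-trione 14 (not isolated)
Conditions: (COCl)2 (1.15 equiv), DMSO (2.4 equiv), CH2Cl2, −78 °C; 12; Et3N (5 equiv), −78 °C → rt, argon; dilute HCl work-up
Reagents that add atoms: none
Why: Swern oxidation of an α-hydroxy ketone to the 1,2-diketone; 14 is an isomer of the catechol, so the Et3N already present should carry the C7 and C8 protons to O6 and O5 and aromatise ring A, and the oxidant is bound to the alcohol before base is added, so little of it is left when the oxidisable catechol appears.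

**Step 6**
Reactants: 15 5,6-dihydroxy-2-(3,4,5-trimethoxyphenyl)-4H-chromen-4-one
Product: 17 cerosilin B, 5,6-dimethoxy-2-(3,4,5-trimethoxyphenyl)-4H-chromen-4-one, via 6-O-methyl ether 16 (not isolated)
Conditions: Me2SO4 (4 equiv), K2CO3 (6 equiv), degassed acetone, reflux, argon
Reagents that add atoms: dimethyl sulfate, COS(=O)(=O)OC
Why: Williamson-type O-methylation of phenols under the classical permethylation conditions for flavones; the free 6-OH reacts first, the 5-OH chelated to the C4 carbonyl follows with excess reagent at reflux, and exclusion of air protects the catecholate from autoxidation.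

**Compound list**
1 | 5-ethynyl-1,2,3-trimethoxybenzene | C#Cc1cc(OC)c(OC)c(OC)c1 | starting material
2 | lithium (3,4,5-trimethoxyphenyl)acetylide | [Li]C#Cc1cc(OC)c(OC)c(OC)c1 | intermediate
3 | lithium 3-(3,4,5-trimethoxyphenyl)propiolate | [Li+].[O-]C(=O)C#Cc1cc(OC)c(OC)c(OC)c1 | intermediate
4 | 3-(3,4,5-trimethoxyphenyl)propiolic acid | OC(=O)C#Cc1cc(OC)c(OC)c(OC)c1 | intermediate
5 | 3-(3,4,5-trimethoxyphenyl)propioloyl chloride | COc1cc(C#CC(=O)Cl)cc(OC)c1OC | intermediate
6 | cyclohexane-1,3-dione | O=C1CCCC(=O)C1 | starting material
7 | 3-oxocyclohex-1-en-1-yl 3-(3,4,5-trimethoxyphenyl)propiolate | COc1cc(C#CC(=O)OC2=CC(=O)CCC2)cc(OC)c1OC | intermediate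
8 | 2-[3-(3,4,5-trimethoxyphenyl)propioloyl]cyclohexane-1,3-dione (drawn as enol) | COc1cc(C#CC(=O)C2=C(O)CCCC2=O)cc(OC)c1OC | intermediate
9 | 2-(3,4,5-trimethoxyphenyl)-7,8-dihydro-4H-chromene-4,5(6H)-dione | COc1cc(C2=CC(=O)C3=C(CCCC3=O)O2)cc(OC)c1OC | intermediate
10 | dilithium 4,5-bis-enolate of 9 (C6 and C8 deprotonated) | COc1cc(C2=CC(O[Li])=C3C(O[Li])=CCC=C3O2)cc(OC)c1OC | intermediate
11 | dilithium salt of 12 (C6 alkoxide, vinylogous diketonate), racemic | COc1cc(C2=CC(O[Li])=C3C(=O)C(O[Li])CC=C3O2)cc(OC)c1OC | intermediate
12 | (±)-6-hydroxy-2-(3,4,5-trimethoxyphenyl)-7,8-dihydro-4H-chromene-4,5(6H)-dione | COc1cc(C2=CC(=O)C3=C(CCC(O)C3=O)O2)cc(OC)c1OC | intermediate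
13 | dimethyl(alkoxy)sulfonium chloride of 12, racemic | COc1cc(C2=CC(=O)C3=C(CCC(O[S+](C)C)C3=O)O2)cc(OC)c1OC.[Cl-] | intermediate
14 | 2-(3,4,5-trimethoxyphenyl)-7,8-dihydro-4H-chromene-4,5,6-trione | COc1cc(C2=CC(=O)C3=C(CCC(=O)C3=O)O2)cc(OC)c1OC | intermediate
15 | 5,6-dihydroxy-2-(3,4,5-trimethoxyphenyl)-4H-chromen-4-one | COc1cc(-c2cc(=O)c3c(O)c(O)ccc3o2)cc(OC)c1OC | intermediate
16 | 5-hydroxy-6-methoxy-2-(3,4,5-trimethoxyphenyl)-4H-chromen-4-one | COc1cc(-c2cc(=O)c3c(O)c(OC)ccc3o2)cc(OC)c1OC | intermediate
17 | cerosilin B, 5,6-dimethoxy-2-(3,4,5-trimethoxyphenyl)-4H-chromen-4-one (achiral) | COc1cc(-c2cc(=O)c3c(OC)c(OC)ccc3o2)cc(OC)c1OC | target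

**Count:** total steps 6; longest linear sequence 6 (1 → 17).

**Steps most likely to fail**

Step 4.
- What may go wrong: incomplete second deprotonation, attack of the oxidant at the vinylogous C8/C4a terminus of the anion, or a second hydroxylation.
- Fallback, from 9 back to 12: strong base is given up altogether. Heating 9 with Mn(OAc)3 in benzene/AcOH is the established α′-acetoxylation of enones and β-alkoxy enones. The acetate is handed over inside a Mn(III) complex held at the C4/C5 carbonyl oxygens, from where only C6–H is within reach. This should give 4,5-dioxo-2-(3,4,5-trimethoxyphenyl)-5,6,7,8-tetrahydro-4H-chromen-6-yl acetate F1. Sc(OTf)3-catalysed methanolysis of F1 under nearly neutral conditions frees the alcohol and rejoins the route at 12.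

Step 3.
- What may go wrong: conjugate addition of amine, chloride or the dione carbon to the triple bond in competition with acyl transfer, oligomerisation of the acid chloride, or stalling of the closure at the unreactive triketone anion.
- Fallback, from 6 back to 9: the alkyne is replaced by its hydrate, a 1,3-diketone, so that no Michael acceptor is present during acylation.
  - Acetylation of 6 (AcCl, Et3N, then DMAP) gives 2-acetylcyclohexane-1,3-dione F2.
  - Its enol is esterified with 3,4,5-trimethoxybenzoyl chloride to 2-acetyl-3-oxocyclohex-1-en-1-yl 3,4,5-trimethoxybenzoate F3.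
  - A Baker–Venkataraman-type transfer (LiHMDS, THF) moves the aroyl group to the acetyl methyl carbon and gives 2-[3-oxo-3-(3,4,5-trimethoxyphenyl)propanoyl]cyclohexane-1,3-dione F4.
  - Acid-catalysed cyclodehydration (TFA), the classical closure of 1,3,5-tricarbonyl compounds to 4-pyranones, leads to 9. It does so without regiochemical ambiguity, because either mode of hemiketal formation gives the same ring.

Step 5.
- What may go wrong: over-oxidation of the emerging catechol to the o-quinone, sulfur alkylation of the phenols by left-over activated DMSO, or base-induced dehydration of the acyloin.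
- Fallback, from 12 back to 16: the alcohol is not oxidised. Hydrogen is instead taken from C7–C8 after the oxygen has been capped.
  - Methylation of 12 with MeI/Ag2O gives 6-methoxy-2-(3,4,5-trimethoxyphenyl)-7,8-dihydro-4H-chromene-4,5(6H)-dione F5.
  - DDQ in refluxing dioxane is tolerated by polymethoxyflavonoids and is the usual reagent for turning fused cyclohexenones into phenols. It dehydrogenates the dienol of F5 to 16.
  - 16 takes up its last methyl group under the conditions of step 6, so no free catechol is ever handled.

**Further compounds**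
F1 | step 4 | 4,5-dioxo-2-(3,4,5-trimethoxyphenyl)-5,6,7,8-tetrahydro-4H-chromen-6-yl acetate (racemic) | COc1cc(C2=CC(=O)C3=C(CCC(OC(C)=O)C3=O)O2)cc(OC)c1OC
F2 | step 3 | 2-acetylcyclohexane-1,3-dione (drawn as enol) | CC(=O)C1=C(O)CCCC1=O
F3 | step 3 | 2-acetyl-3-oxocyclohex-1-en-1-yl 3,4,5-trimethoxybenzoate | COc1cc(C(=O)OC2=C(C(C)=O)C(=O)CCC2)cc(OC)c1OC
F4 | step 3 | 2-[3-oxo-3-(3,4,5-trimethoxyphenyl)propanoyl]cyclohexane-1,3-dione (drawn as enol) | COc1cc(C(=O)CC(=O)C2=C(O)CCCC2=O)cc(OC)c1OC
F5 | step 5 | 6-methoxy-2-(3,4,5-trimethoxyphenyl)-7,8-dihydro-4H-chromene-4,5(6H)-dione (racemic) | COc1cc(C2=CC(=O)C3=C(CCC(OC)C3=O)O2)cc(OC)c1OC
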